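**Retrosynthetic overview**
- The strategy rests on the open-chain C7–C8 pair: C7 (benzylic, acetoxy, on the 3,4,5-trimethoxyphenyl ring) and C8 (ether oxygen to the 2,6-dimethoxy-4-propenylphenyl ring) are adjacent syn-dioxygenated stereocentres, with C9 as a methyl group.
- C7–OAc comes from acetylation of the alcohol; the C9 methyl comes from a CH2OH group by tosylation and hydride displacement.
- The C7–C8 bond and both stereocentres come from an oxazolidinone-controlled boron aldol of aryloxyacetyl imide 7 with 3,4,5-trimethoxybenzaldehyde 8.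
- Imide 7 comes from acid 4 and auxiliary 5; acid 4 from (E)-propenylphenol 2 and bromoacetic acid; phenol 2 from the allylphenol 1 by alkene isomerisation.
- No ring is formed: both benzene rings are bought, and the oxazolidinone ring is a recoverable auxiliary.

Key step: step 4

Remark on the chemistry: neolignan numbering is used (C7 benzylic acetoxy carbon, C8 aryloxy carbon, C9 methyl). The aldol adduct (2S,3R) has the same spatial arrangement as (7R,8R) in the target; only the CIP ranking at C8 changes when C9 goes from acyl to CH2OH to CH3.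

**Route**

Step 1
Reactants: 1 4-allyl-2,6-dimethoxyphenol
Product: 2 (E)-2,6-dimethoxy-4-(prop-1-enyl)phenol
Conditions: RuHCl(CO)(PPh3)3 (1 mol %), toluene, 80 °C, Ar
Reagents that add atoms: none
Why: Ruthenium-hydride alkene isomerisation (hydrometalation then β-hydride elimination) moves the terminal double bond into conjugation with the arene, and under thermodynamic control the (E)-propenyl isomer should dominate strongly, with any minor Z isomer to be removed by recrystallisation at the stage of 2, 4 or 7.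

Step 2
Reactants: 2 (E)-2,6-dimethoxy-4-(prop-1-enyl)phenol; 3 bromoacetic acid
Product: 4 2-[2,6-dimethoxy-4-((E)-prop-1-enyl)phenoxy]acetic acid
Conditions: NaH (2.5 equiv), THF–DMF (4:1), 0 → 40 °C, Ar; then 1 M HCl, 0 °C
Reagents that add atoms: none
Why: Williamson ether synthesis in which the nucleophilic 2,6-dimethoxyphenoxide displaces bromide from the bromoacetate carboxylate (SN2 at a primary α-halo carboxylate), the inert atmosphere protecting the oxidisable phenoxide and the basic medium leaving the propenyl group untouched.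

Step 3
Reactants: 4 2-[2,6-dimethoxy-4-((E)-prop-1-enyl)phenoxy]acetic acid; 5 (S)-4-benzyloxazolidin-2-one
Product: 7 (S)-4-benzyl-3-{2-[2,6-dimethoxy-4-((E)-prop-1-enyl)phenoxy]acetyl}oxazolidin-2-one, via mixed pivalic anhydride 6 (not isolated)
Conditions: PivCl, Et3N, THF, −20 °C; then 5, LiCl, −20 °C → rt
Reagents that add atoms: none
Why: Mixed-anhydride N-acylation in which the LiCl/Et3N-activated oxazolidinone attacks the less hindered aryloxyacetyl carbonyl of 6 rather than the tert-butyl-shielded pivaloyl carbonyl, leaving the auxiliary stereocentre untouched.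

Step 4
Reactants: 7 (S)-4-benzyl-3-{2-[2,6-dimethoxy-4-((E)-prop-1-enyl)phenoxy]acetyl}oxazolidin-2-one; 8 3,4,5-trimethoxybenzaldehyde
Product: 11 (S)-4-benzyl-3-{(2S,3R)-2-[2,6-dimethoxy-4-((E)-prop-1-enyl)phenoxy]-3-hydroxy-3-(3,4,5-trimethoxyphenyl)propanoyl}oxazolidin-2-one, via (Z)-dibutylboron enolate 9 (not isolated), via dibutylboron aldolate 10 (not isolated)
Conditions: Bu2BOTf (1.2 equiv), Et3N (1.4 equiv), CH2Cl2, −78 → 0 °C; then 8, −78 → 0 °C; pH 7 buffer, MeOH, 30% H2O2, 0 °C
Reagents that add atoms: none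
Why: Soft enolisation with Bu2BOTf/Et3N should give the (Z)-boron enolate 9 (allylic strain in the imide disfavours the E geometry), which adds to the aldehyde through a closed Zimmerman–Traxler chair to give boron aldolate 10, cleaved oxidatively to 11. The closest known reaction type is the Evans boron syn-aldol of alkoxyacetyl and aryloxyacetyl oxazolidinones with aromatic aldehydes. No ring is closed; the single new skeletal bond is C7–C8. The C8 centre (C2 of the acyl chain) is set by the auxiliary: boron has no free site for chelation, so the oxazolidinone carbonyl lies opposed to the enolate oxygen and the benzyl group blocks one enolate face. The C7 centre (C3) is set relative to C8 by the chair, with the trimethoxyphenyl group equatorial and the Z geometry translating into the syn relationship. The step needs both enantio- and syn-diastereoselectivity, and the (Z)-enolate plus the (S)-benzyl group should deliver the (2S,3R) adduct, which is the (7R,8R) arrangement of the target.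

Step 5
Reactants: 11 (S)-4-benzyl-3-{(2S,3R)-2-[2,6-dimethoxy-4-((E)-prop-1-enyl)phenoxy]-3-hydroxy-3-(3,4,5-trimethoxyphenyl)propanoyl}oxazolidin-2-one
Product: 12 (1R,2R)-2-[2,6-dimethoxy-4-((E)-prop-1-enyl)phenoxy]-1-(3,4,5-trimethoxyphenyl)propane-1,3-diol
Conditions: LiBH4 (2 equiv), MeOH (1 equiv), THF, 0 °C; aq. NH4Cl
Reagents that add atoms: none
Why: Reductive cleavage of the N-acyloxazolidinone, in which borohydride attacks the exocyclic imide carbonyl and reduces it to CH2OH, should release the auxiliary for recovery and leave both stereocentres, the aryl ethers and the propenyl group unchanged.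

Step 6
Reactants: 12 (1R,2R)-2-[2,6-dimethoxy-4-((E)-prop-1-enyl)phenoxy]-1-(3,4,5-trimethoxyphenyl)propane-1,3-diol
Product: 13 (2R,3R)-2-[2,6-dimethoxy-4-((E)-prop-1-enyl)phenoxy]-3-hydroxy-3-(3,4,5-trimethoxyphenyl)propyl 4-methylbenzenesulfonate
Conditions: TsCl (1.05 equiv), pyridine, CH2Cl2, 0 °C
Reagents that add atoms: p-toluenesulfonyl chloride, Cc1ccc(cc1)S(=O)(=O)Cl
Why: Chemoselective sulfonylation, since the unhindered primary hydroxyl should react with TsCl much faster than the secondary benzylic hydroxyl crowded by the neighbouring aryloxy group.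

Step 7
Reactants: 13 (2R,3R)-2-[2,6-dimethoxy-4-((E)-prop-1-enyl)phenoxy]-3-hydroxy-3-(3,4,5-trimethoxyphenyl)propyl 4-methylbenzenesulfonate
Product: 14 (1R,2R)-2-[2,6-dimethoxy-4-((E)-prop-1-enyl)phenoxy]-1-(3,4,5-trimethoxyphenyl)propan-1-ol
Conditions: LiEt3BH (3 equiv), THF, 0 °C → rt; aq. NH4Cl
Reagents that add atoms: none
Why: SN2 hydride displacement of the primary tosylate by Super-Hydride turns CH2OTs into the C9 methyl without touching C7 or C8, the C7 hydroxyl being carried as its lithium alkoxide and the temperature kept low so that hydride transfer outruns oxetane closure, fragmentation or addition to the styrene.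

Step 8
Reactants: 14 (1R,2R)-2-[2,6-dimethoxy-4-((E)-prop-1-enyl)phenoxy]-1-(3,4,5-trimethoxyphenyl)propan-1-ol
Product: 15 (1R,2R)-2-[2,6-dimethoxy-4-((E)-prop-1-enyl)phenoxy]-1-(3,4,5-trimethoxyphenyl)propyl acetate (Compound NP-024268)
Conditions: Ac2O, pyridine, DMAP (cat.), CH2Cl2, rt; neutral work-up
Reagents that add atoms: acetic anhydride, CC(=O)OC(C)=O
Why: DMAP-catalysed O-acylation of the secondary benzylic alcohol takes place at oxygen only, so the C7 configuration is retained, and the non-acidic work-up avoids ionisation of the electron-rich benzylic acetate.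

**Compound list**
1 | 4-allyl-2,6-dimethoxyphenol | C=CCc1cc(OC)c(O)c(OC)c1 | starting material
2 | (E)-2,6-dimethoxy-4-(prop-1-enyl)phenol | C/C=C/c1cc(OC)c(O)c(OC)c1 | intermediate
3 | bromoacetic acid | OC(=O)CBr | starting material
4 | 2-[2,6-dimethoxy-4-((E)-prop-1-enyl)phenoxy]acetic acid | C/C=C/c1cc(OC)c(OCC(=O)O)c(OC)c1 | intermediate
5 | (S)-4-benzyloxazolidin-2-one | O=C1N[C@@H](Cc2ccccc2)CO1 | starting material
6 | mixed pivalic anhydride of acid 4 (not isolated) | C/C=C/c1cc(OC)c(OCC(=O)OC(=O)C(C)(C)C)c(OC)c1 | intermediate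
7 | (S)-4-benzyl-3-{2-[2,6-dimethoxy-4-((E)-prop-1-enyl)phenoxy]acetyl}oxazolidin-2-one | C/C=C/c1cc(OC)c(OCC(=O)N2[C@@H](Cc3ccccc3)COC2=O)c(OC)c1 | intermediate
8 | 3,4,5-trimethoxybenzaldehyde | COc1cc(C=O)cc(OC)c1OC | starting material
9 | (Z)-dibutylboron enolate of imide 7 (not isolated) | C/C=C/c1cc(OC)c(O/C=C(\OB(CCCC)CCCC)N2[C@@H](Cc3ccccc3)COC2=O)c(OC)c1 | intermediate
10 | dibutylboron aldolate of 11 (not isolated) | C/C=C/c1cc(OC)c(O[C@@H]([C@H](OB(CCCC)CCCC)c2cc(OC)c(OC)c(OC)c2)C(=O)N2[C@@H](Cc3ccccc3)COC2=O)c(OC)c1 | intermediate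
11 | (S)-4-benzyl-3-{(2S,3R)-2-[2,6-dimethoxy-4-((E)-prop-1-enyl)phenoxy]-3-hydroxy-3-(3,4,5-trimethoxyphenyl)propanoyl}oxazolidin-2-one | C/C=C/c1cc(OC)c(O[C@@H]([C@H](O)c2cc(OC)c(OC)c(OC)c2)C(=O)N2[C@@H](Cc3ccccc3)COC2=O)c(OC)c1 | intermediate
12 | (1R,2R)-2-[2,6-dimethoxy-4-((E)-prop-1-enyl)phenoxy]-1-(3,4,5-trimethoxyphenyl)propane-1,3-diol | C/C=C/c1cc(OC)c(O[C@@H]([C@H](O)c2cc(OC)c(OC)c(OC)c2)CO)c(OC)c1 | intermediate
13 | (2R,3R)-2-[2,6-dimethoxy-4-((E)-prop-1-enyl)phenoxy]-3-hydroxy-3-(3,4,5-trimethoxyphenyl)propyl 4-methylbenzenesulfonate | C/C=C/c1cc(OC)c(O[C@@H]([C@H](O)c2cc(OC)c(OC)c(OC)c2)COS(=O)(=O)c2ccc(C)cc2)c(OC)c1 | intermediate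
14 | (1R,2R)-2-[2,6-dimethoxy-4-((E)-prop-1-enyl)phenoxy]-1-(3,4,5-trimethoxyphenyl)propan-1-ol | C/C=C/c1cc(OC)c(O[C@H](C)[C@H](O)c2cc(OC)c(OC)c(OC)c2)c(OC)c1 | intermediate
15 | (1R,2R)-2-[2,6-dimethoxy-4-((E)-prop-1-enyl)phenoxy]-1-(3,4,5-trimethoxyphenyl)propyl acetate, (7R,8R), Compound NP-024268 | C/C=C/c1cc(OC)c(O[C@H](C)[C@H](OC(C)=O)c2cc(OC)c(OC)c(OC)c2)c(OC)c1 | target

**Step count**
Total steps: 8. Longest linear sequence: 8 steps (1 → 2 → 4 → 7 → 11 → 12 → 13 → 14 → 15).

**Steps most likely to fail**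

Step 4 (key aldol). Enolisation of the bulky aryloxyacetyl imide may be incomplete or not geometrically clean, and addition to the electron-rich aldehyde may reverse on warming, so diastereoselectivity could erode. The fallback takes C8 from the chiral pool and sets C7 by substrate-controlled reduction; it sets out from phenol 2 and rejoins the route at alcohol 14.
- Mitsunobu etherification of 2 with ethyl (S)-lactate (PPh3, DIAD, THF, 0 °C → rt) should give, with inversion, ethyl (R)-2-[2,6-dimethoxy-4-((E)-prop-1-enyl)phenoxy]propanoate F1.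
- Treatment with MeNHOMe·HCl and iPrMgCl (THF, −20 °C) should give the Weinreb amide (R)-2-[2,6-dimethoxy-4-((E)-prop-1-enyl)phenoxy]-N-methoxy-N-methylpropanamide F2.
- Addition of 3,4,5-trimethoxyphenylmagnesium bromide (from 5-bromo-1,2,3-trimethoxybenzene, THF, 0 °C) should give (R)-2-[2,6-dimethoxy-4-((E)-prop-1-enyl)phenoxy]-1-(3,4,5-trimethoxyphenyl)propan-1-one F3.
- Felkin–Anh reduction with a bulky non-chelating hydride (L-Selectride, THF, −78 °C), with the aryloxy group anti to the incoming hydride, is expected to favour the 7,8-syn alcohol 14, which is then acetylated as in step 8.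

Step 7 (tosylate reduction). The C7 lithium alkoxide may attack C9 (oxetane closure) or trigger 1,3-fragmentation to aldehyde and aryl vinyl ether before hydride displacement is complete. The fallback removes the alkoxide by masking C7–OH; it sets out from tosylate 13 and rejoins at alcohol 14.
- Silylation (TBSOTf, 2,6-lutidine, CH2Cl2, −78 °C) should give (2R,3R)-3-(tert-butyldimethylsilyloxy)-2-[2,6-dimethoxy-4-((E)-prop-1-enyl)phenoxy]-3-(3,4,5-trimethoxyphenyl)propyl 4-methylbenzenesulfonate F4.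
- LiEt3BH (THF, 0 °C → rt) should then give tert-butyl{(1R,2R)-2-[2,6-dimethoxy-4-((E)-prop-1-enyl)phenoxy]-1-(3,4,5-trimethoxyphenyl)propoxy}dimethylsilane F5.
- TBAF (THF, 0 °C → rt) should release 14.

Step 5 (auxiliary cleavage). The bulky α-aryloxy group may divert hydride to the endocyclic carbamate carbonyl (ring-opened hydroxyamide), or the basic medium may cause retro-aldol loss of the adduct. The fallback separates cleavage from reduction; it sets out from adduct 11 and rejoins at diol 12.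
- Hydroperoxide cleavage (LiOH, H2O2, THF–H2O, 0 °C), which is selective for the exocyclic carbonyl, should give (2S,3R)-2-[2,6-dimethoxy-4-((E)-prop-1-enyl)phenoxy]-3-hydroxy-3-(3,4,5-trimethoxyphenyl)propanoic acid F6 and recovered auxiliary.
- Esterification (TMSCHN2, MeOH–toluene, 0 °C) should give methyl (2S,3R)-2-[2,6-dimethoxy-4-((E)-prop-1-enyl)phenoxy]-3-hydroxy-3-(3,4,5-trimethoxyphenyl)propanoate F7.
- Reduction of this α-oxygen-activated ester (LiBH4, THF, 0 °C → rt) should give 12.

**Further compounds**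
F1 | step 4 | ethyl (R)-2-[2,6-dimethoxy-4-((E)-prop-1-enyl)phenoxy]propanoate | C/C=C/c1cc(OC)c(O[C@H](C)C(=O)OCC)c(OC)c1
F2 | step 4 | (R)-2-[2,6-dimethoxy-4-((E)-prop-1-enyl)phenoxy]-N-methoxy-N-methylpropanamide | C/C=C/c1cc(OC)c(O[C@H](C)C(=O)N(C)OC)c(OC)c1
F3 | step 4 | (R)-2-[2,6-dimethoxy-4-((E)-prop-1-enyl)phenoxy]-1-(3,4,5-trimethoxyphenyl)propan-1-one | C/C=C/c1cc(OC)c(O[C@H](C)C(=O)c2cc(OC)c(OC)c(OC)c2)c(OC)c1
F4 | step 7 | (2R,3R)-3-(tert-butyldimethylsilyloxy)-2-[2,6-dimethoxy-4-((E)-prop-1-enyl)phenoxy]-3-(3,4,5-trimethoxyphenyl)propyl 4-methylbenzenesulfonate | C/C=C/c1cc(OC)c(O[C@@H]([C@H](O[Si](C)(C)C(C)(C)C)c2cc(OC)c(OC)c(OC)c2)COS(=O)(=O)c2ccc(C)cc2)c(OC)c1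
F5 | step 7 | tert-butyl{(1R,2R)-2-[2,6-dimethoxy-4-((E)-prop-1-enyl)phenoxy]-1-(3,4,5-trimethoxyphenyl)propoxy}dimethylsilane | C/C=C/c1cc(OC)c(O[C@H](C)[C@H](O[Si](C)(C)C(C)(C)C)c2cc(OC)c(OC)c(OC)c2)c(OC)c1
F6 | step 5 | (2S,3R)-2-[2,6-dimethoxy-4-((E)-prop-1-enyl)phenoxy]-3-hydroxy-3-(3,4,5-trimethoxyphenyl)propanoic acid | C/C=C/c1cc(OC)c(O[C@@H]([C@H](O)c2cc(OC)c(OC)c(OC)c2)C(=O)O)c(OC)c1
F7 | step 5 | methyl (2S,3R)-2-[2,6-dimethoxy-4-((E)-prop-1-enyl)phenoxy]-3-hydroxy-3-(3,4,5-trimethoxyphenyl)propanoate | C/C=C/c1cc(OC)c(O[C@@H]([C@H](O)c2cc(OC)c(OC)c(OC)c2)C(=O)OC)c(OC)c1
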